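**Retrosynthetic overview**

1. The (2R,3R)-flavanonol 28 is traced back through MOM removal and a trans-selective hydroxylation at C3 to (2S)-flavanone 25, and this to flavone 23 by enantioselective hydride addition to C2. Both stereocentres are therefore set after ring C exists.
2. Feature that carries the plan: in ring C, C4 is a one-carbon carbonyl unit held between C4a of ring A and C3, and C2–C3 with ring B attached has the connectivity of an arylacetylene. Ring C is therefore cut at C4a–C4, C4–C3 and O1–C2 into iodophenol 7, carbon monoxide 20 and alkyne 19.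
3. Iodophenol 7 comes from phloroglucinol: bis-MOM ether, iodination beside the free OH, then O-allylation, Claisen rearrangement and cross-metathesis place the C8 prenyl group on the other side of the same OH (the future O1).
4. Alkyne 19 comes from resorcinol bis-MOM ether by three directed ortho-metalations (geranyl, prenyl, formyl) and Seyferth–Gilbert homologation.
5. Ring order: rings A and B are the benzene rings of the starting phenols; ring C is the only ring built, in step 11.

Key step: step 11

Abbreviations: MOM = methoxymethyl; prenyl = 3-methylbut-2-en-1-yl; geranyl = (2E)-3,7-dimethylocta-2,6-dien-1-yl.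

Assumption: (S)-DTBM-SEGPHOS is taken as the ligand antipode that sends hydride to the C2 face giving the (2S)-flavanone; the sense is to be confirmed on 25, and the (R)-ligand is used instead if it proves opposite.

**Route**

Step 1
Reactants: 1 phloroglucinol
Product: 2 3,5-bis(methoxymethoxy)phenol
Conditions: MOMCl (2.1 equiv), i-Pr2NEt (2.5 equiv), CH2Cl2–DMF, 0 °C to rt; chromatography, mono- and tris-ethers recycled
Reagents that add atoms: chloromethyl methyl ether, COCCl
Why: Williamson-type O-alkylation of a threefold symmetric triol, so that only the degree of etherification has to be controlled and the under- and over-alkylated ethers can be separated and recycled.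

Step 2
Reactants: 2 3,5-bis(methoxymethoxy)phenol
Product: 3 2-iodo-3,5-bis(methoxymethoxy)phenol
Conditions: I2 (1.0 equiv), NaHCO3, THF–H2O, 0 °C
Reagents that add atoms: iodine, II
Why: Electrophilic aromatic iodination through the phenoxide, expected at one of the two equivalent carbons ortho to the free OH because the third site is flanked by two MOM ethers; it is done before any alkene is present, so that iodoetherification of a prenyl group cannot compete.

Step 3
Reactants: 3 2-iodo-3,5-bis(methoxymethoxy)phenol
Product: 4 1-(allyloxy)-2-iodo-3,5-bis(methoxymethoxy)benzene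
Conditions: allyl bromide, K2CO3, DMF, rt
Reagents that add atoms: allyl bromide, C=CCBr
Why: Williamson ether synthesis on the single free phenol.

Step 4
Reactants: 4 1-(allyloxy)-2-iodo-3,5-bis(methoxymethoxy)benzene
Product: 6 2-allyl-6-iodo-3,5-bis(methoxymethoxy)phenol, via dienone 5 (not isolated)
Conditions: N,N-diethylaniline, 180 °C
Reagents that add atoms: none
Why: Aromatic Claisen rearrangement: the [3,3] shift goes to the only ortho carbon that bears hydrogen (the other carries iodine) and dienone 5 tautomerises to the phenol, which fixes the allyl group next to the future O1.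

Step 5
Reactants: 6 2-allyl-6-iodo-3,5-bis(methoxymethoxy)phenol
Product: 7 2-iodo-3,5-bis(methoxymethoxy)-6-prenylphenol
Conditions: 2-methyl-2-butene (excess), second-generation Grubbs catalyst RuCl2(=CHPh)(PCy3)(H2IMes) (3 mol %), CH2Cl2, 40 °C
Reagents that add atoms: 2-methyl-2-butene, CC=C(C)C
Why: Olefin cross-metathesis of a terminal alkene with 2-methyl-2-butene, which turns the allyl group into a prenyl group with loss of propene and tolerates the aryl iodide, the phenol and the MOM ethers.

Step 6
Reactants: 8 resorcinol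
Product: 9 1,3-bis(methoxymethoxy)benzene
Conditions: NaH (2.4 equiv), MOMCl (2.4 equiv), DMF, 0 °C to rt
Reagents that add atoms: chloromethyl methyl ether, COCCl
Why: Williamson ether synthesis on both phenols.

Step 7
Reactants: 9 1,3-bis(methoxymethoxy)benzene; 10 geranyl bromide
Product: 12 2-geranyl-1,3-bis(methoxymethoxy)benzene, via aryllithium 11 (not isolated)
Conditions: n-BuLi, THF, 0 °C to rt; CuI (10 mol %), then 10, –78 °C to rt
Reagents that add atoms: none
Why: Directed ortho-metalation at C2, the position activated by both MOM ethers, followed by copper-catalysed SN2 allylation, which leaves the E alkene of the geranyl group unchanged.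

Step 8
Reactants: 12 2-geranyl-1,3-bis(methoxymethoxy)benzene; 13 prenyl bromide
Product: 15 2-geranyl-1,3-bis(methoxymethoxy)-4-prenylbenzene, via aryllithium 14 (not isolated)
Conditions: n-BuLi, TMEDA, THF, 0 °C; CuI (10 mol %), then 13, –78 °C to rt
Reagents that add atoms: none
Why: Second directed ortho-metalation at C4 (equivalent to C6) beside one MOM ether and copper-catalysed SN2 allylation; ring lithiation guided by the MOM oxygen is expected to be faster than deprotonation of the benzylic–allylic CH2.

Step 9
Reactants: 15 2-geranyl-1,3-bis(methoxymethoxy)-4-prenylbenzene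
Product: 18 3-geranyl-2,4-bis(methoxymethoxy)-5-prenylbenzaldehyde, via aryllithium 16 (not isolated), via lithium hemiaminolate 17 (not isolated)
Conditions: n-BuLi, TMEDA, THF, 0 °C; DMF, –78 °C to rt; H2O
Reagents that add atoms: N,N-dimethylformamide, CN(C)C=O
Why: Third directed ortho-metalation at the last ring position beside a MOM ether and formylation with DMF; hemiaminolate 17 releases the aldehyde on aqueous work-up.

Step 10
Reactants: 18 3-geranyl-2,4-bis(methoxymethoxy)-5-prenylbenzaldehyde
Product: 19 1-ethynyl-3-geranyl-2,4-bis(methoxymethoxy)-5-prenylbenzene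
Conditions: dimethyl (1-diazo-2-oxopropyl)phosphonate, K2CO3, MeOH, 0 °C to rt
Reagents that add atoms: dimethyl (1-diazo-2-oxopropyl)phosphonate, CC(=O)C(=[N+]=[N-])P(=O)(OC)OC
Why: Seyferth–Gilbert homologation in its Ohira–Bestmann form: the diazomethylphosphonate made by methanolysis adds to the aldehyde, and loss of dimethyl phosphate and N2 with a 1,2-hydride shift gives the terminal alkyne under conditions mild enough for MOM ethers and alkenes.

Step 11
Reactants: 7 2-iodo-3,5-bis(methoxymethoxy)-6-prenylphenol; 19 1-ethynyl-3-geranyl-2,4-bis(methoxymethoxy)-5-prenylbenzene; 20 carbon monoxide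
Product: 23 3'-geranyl-5,7,2',4'-tetrakis(methoxymethoxy)-8,5'-diprenylflavone, via ynone 21 (not isolated), via enaminone 22 (not isolated)
Conditions: PdCl2(PPh3)2 (5 mol %), CO (20 bar), Et2NH, 110 °C
Reagents that add atoms: none
Why: Zerovalent palladium formed from PdCl2(PPh3)2 inserts into the C4a–I bond of 7, CO insertion gives the aroylpalladium iodide, and amine-assisted alkynylation with 19 followed by reductive elimination forms C4a–C4 and C4–C3 in ynone 21. Diethylamine then adds to the ynone to give enaminone 22, and the free phenol displaces the amine at C2 by addition–elimination, which forms O1–C2 and closes ring C as a six-membered ring (overall 6-endo on the alkyne, with the amine relay directing attack to C2 and away from the 5-exo aurone). The closest known reaction is the carbonylative Sonogashira coupling of 2-iodophenols with terminal alkynes in a secondary amine, which gives flavones directly. No stereocentre is formed. The step needs CO insertion to outrun direct alkynylation (which would lead to a 2-arylbenzofuran) and amide formation; the electron-rich, doubly ortho-substituted aryl group on palladium should migrate to CO readily, and the raised CO pressure supports this. The direction of ring closure is fixed by the substrate, because O1 is the only unprotected oxygen of ring A and it sits next to the C8 prenyl group.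

Step 12
Reactants: 23 3'-geranyl-5,7,2',4'-tetrakis(methoxymethoxy)-8,5'-diprenylflavone
Product: 25 (2S)-3'-geranyl-5,7,2',4'-tetrakis(methoxymethoxy)-8,5'-diprenylflavanone, via enol silane 24 (not isolated)
Conditions: Cu(OAc)2 (5 mol %), (S)-DTBM-SEGPHOS (5.5 mol %), (EtO)2MeSiH (3 equiv), toluene, 0 °C to rt; then AcOH–H2O–THF, 0 °C
Reagents that add atoms: none
Why: Copper hydride-catalysed enantioselective conjugate reduction of a chromone-type enone: the bisphosphine-bound CuH delivers hydride to C2 on the face chosen by the ligand, which sets C2 as S, the copper enolate is silylated by the silane to enol silane 24 with return of CuH, and mild hydrolysis gives the ketone; isolated trisubstituted alkenes do not react with CuH.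

Step 13
Reactants: 25 (2S)-3'-geranyl-5,7,2',4'-tetrakis(methoxymethoxy)-8,5'-diprenylflavanone
Product: 27 (2R,3R)-3'-geranyl-3-hydroxy-5,7,2',4'-tetrakis(methoxymethoxy)-8,5'-diprenylflavanone, via potassium enolate 26 (not isolated)
Conditions: KN(SiMe3)2 (1.1 equiv), THF, –78 °C; 2-(phenylsulfonyl)-3-phenyloxaziridine (1.3 equiv), –78 °C; AcOH, –78 °C
Reagents that add atoms: 2-(phenylsulfonyl)-3-phenyloxaziridine, O=S(=O)(c1ccccc1)N1OC1c1ccccc1
Why: Enolate hydroxylation with an N-sulfonyloxaziridine (Davis oxidation): the enolate made at –78 °C attacks the oxaziridine oxygen on the C3 face opposite to the C2 aryl group, which gives the 2,3-trans alcohol (3R; C2 is unchanged in space and becomes R only by the priority change), and at this temperature the oxaziridine should leave the four trisubstituted alkenes alone and the enolate should not open ring C.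

Step 14
Reactants: 27 (2R,3R)-3'-geranyl-3-hydroxy-5,7,2',4'-tetrakis(methoxymethoxy)-8,5'-diprenylflavanone
Product: 28 (2R,3R)-3'-geranyl-3,5,7,2',4'-pentahydroxy-8,5'-diprenylflavanone (CNP0149909.1)
Conditions: aq. HCl (3 M), MeOH, 40 °C
Reagents that add atoms: none
Why: Acid-catalysed acetal exchange with methanol cleaves all four MOM ethers as dimethoxymethane; dilute acid at moderate temperature is used so that the prenyl and geranyl alkenes are not protonated and closed onto the neighbouring phenols, and the 2,3-trans arrangement is the stable one, so C2 and C3 should keep their configuration.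

**Compound list**

1 | phloroglucinol | Oc1cc(O)cc(O)c1 | starting material
2 | 3,5-bis(methoxymethoxy)phenol | COCOc1cc(O)cc(OCOC)c1 | intermediate
3 | 2-iodo-3,5-bis(methoxymethoxy)phenol | COCOc1cc(O)c(I)c(OCOC)c1 | intermediate
4 | 1-(allyloxy)-2-iodo-3,5-bis(methoxymethoxy)benzene | C=CCOc1cc(OCOC)cc(OCOC)c1I | intermediate
5 | 6-allyl-2-iodo-3,5-bis(methoxymethoxy)cyclohexa-2,4-dien-1-one (racemic, not isolated) | C=CCC1C(=O)C(I)=C(OCOC)C=C1OCOC | intermediate
6 | 2-allyl-6-iodo-3,5-bis(methoxymethoxy)phenol | C=CCc1c(O)c(I)c(OCOC)cc1OCOC | intermediate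
7 | 2-iodo-3,5-bis(methoxymethoxy)-6-prenylphenol | CC(C)=CCc1c(O)c(I)c(OCOC)cc1OCOC | intermediate
8 | resorcinol | Oc1cccc(O)c1 | starting material
9 | 1,3-bis(methoxymethoxy)benzene | COCOc1cccc(OCOC)c1 | intermediate
10 | geranyl bromide | CC(C)=CCC/C(C)=C/CBr | starting material
11 | 2,6-bis(methoxymethoxy)phenyllithium (not isolated) | [Li]c1c(OCOC)cccc1OCOC | intermediate
12 | 2-geranyl-1,3-bis(methoxymethoxy)benzene | CC(C)=CCC/C(C)=C/Cc1c(OCOC)cccc1OCOC | intermediate
13 | prenyl bromide | CC(C)=CCBr | starting material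
14 | 3-geranyl-2,4-bis(methoxymethoxy)phenyllithium (not isolated) | CC(C)=CCC/C(C)=C/Cc1c(OCOC)ccc([Li])c1OCOC | intermediate
15 | 2-geranyl-1,3-bis(methoxymethoxy)-4-prenylbenzene | CC(C)=CCC/C(C)=C/Cc1c(OCOC)ccc(CC=C(C)C)c1OCOC | intermediate
16 | 3-geranyl-2,4-bis(methoxymethoxy)-5-prenylphenyllithium (not isolated) | CC(C)=CCC/C(C)=C/Cc1c(OCOC)c(CC=C(C)C)cc([Li])c1OCOC | intermediate
17 | lithium (dimethylamino)[3-geranyl-2,4-bis(methoxymethoxy)-5-prenylphenyl]methanolate (not isolated) | CC(C)=CCC/C(C)=C/Cc1c(OCOC)c(CC=C(C)C)cc(C([O-])N(C)C)c1OCOC.[Li+] | intermediate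
18 | 3-geranyl-2,4-bis(methoxymethoxy)-5-prenylbenzaldehyde | CC(C)=CCC/C(C)=C/Cc1c(OCOC)c(CC=C(C)C)cc(C=O)c1OCOC | intermediate
19 | 1-ethynyl-3-geranyl-2,4-bis(methoxymethoxy)-5-prenylbenzene | CC(C)=CCC/C(C)=C/Cc1c(OCOC)c(CC=C(C)C)cc(C#C)c1OCOC | intermediate
20 | carbon monoxide | [C-]#[O+] | starting material
21 | 1-[2-hydroxy-4,6-bis(methoxymethoxy)-3-prenylphenyl]-3-[3-geranyl-2,4-bis(methoxymethoxy)-5-prenylphenyl]prop-2-yn-1-one (not isolated) | CC(C)=CCC/C(C)=C/Cc1c(OCOC)c(CC=C(C)C)cc(C#CC(=O)c2c(O)c(CC=C(C)C)c(OCOC)cc2OCOC)c1OCOC | intermediate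
22 | 3-(diethylamino)-1-[2-hydroxy-4,6-bis(methoxymethoxy)-3-prenylphenyl]-3-[3-geranyl-2,4-bis(methoxymethoxy)-5-prenylphenyl]prop-2-en-1-one (alkene geometry not defined, not isolated) | CC(C)=CCC/C(C)=C/Cc1c(OCOC)c(CC=C(C)C)cc(C(=CC(=O)c2c(O)c(CC=C(C)C)c(OCOC)cc2OCOC)N(CC)CC)c1OCOC | intermediate
23 | 3'-geranyl-5,7,2',4'-tetrakis(methoxymethoxy)-8,5'-diprenylflavone | CC(C)=CCC/C(C)=C/Cc1c(OCOC)c(CC=C(C)C)cc(-c2cc(=O)c3c(OCOC)cc(OCOC)c(CC=C(C)C)c3o2)c1OCOC | intermediate
24 | (2S)-4-[diethoxy(methyl)silyloxy]-2-[3-geranyl-2,4-bis(methoxymethoxy)-5-prenylphenyl]-5,7-bis(methoxymethoxy)-8-prenyl-2H-chromene (not isolated) | CC(C)=CCC/C(C)=C/Cc1c(OCOC)c(CC=C(C)C)cc([C@H]2Oc3c(CC=C(C)C)c(OCOC)cc(OCOC)c3C(O[Si](C)(OCC)OCC)=C2)c1OCOC | intermediate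
25 | (2S)-3'-geranyl-5,7,2',4'-tetrakis(methoxymethoxy)-8,5'-diprenylflavanone | CC(C)=CCC/C(C)=C/Cc1c(OCOC)c(CC=C(C)C)cc([C@H]2Oc3c(CC=C(C)C)c(OCOC)cc(OCOC)c3C(=O)C2)c1OCOC | intermediate
26 | potassium enolate of 25 (C3=C4, O4 as oxide; not isolated) | CC(C)=CCC/C(C)=C/Cc1c(OCOC)c(CC=C(C)C)cc([C@H]2Oc3c(CC=C(C)C)c(OCOC)cc(OCOC)c3C([O-])=C2)c1OCOC.[K+] | intermediate
27 | (2R,3R)-3'-geranyl-3-hydroxy-5,7,2',4'-tetrakis(methoxymethoxy)-8,5'-diprenylflavanone | CC(C)=CCC/C(C)=C/Cc1c(OCOC)c(CC=C(C)C)cc([C@H]2Oc3c(CC=C(C)C)c(OCOC)cc(OCOC)c3C(=O)[C@@H]2O)c1OCOC | intermediate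
28 | (2R,3R)-3'-geranyl-3,5,7,2',4'-pentahydroxy-8,5'-diprenylflavanone (CNP0149909.1) | CC(C)=CCC/C(C)=C/Cc1c(O)c(CC=C(C)C)cc([C@H]2Oc3c(CC=C(C)C)c(O)cc(O)c3C(=O)[C@@H]2O)c1O | target

**Step count and risks**

Total steps: 14. Longest linear sequence: 9 steps (steps 1–5 and 11–14, or equally steps 6–14).

Steps most likely to fail:

Step 11. Oxidative addition into the hindered, electron-rich C4a–I bond may be slow, alkynylation may outrun CO insertion, or the amine may intercept the aroylpalladium species, so that ring C is not assembled. The fallback sets out from 7 and 19, returns at ynone 21 and goes on from there to 23; it forms the same three bonds without palladium or CO. Treatment of 7 with n-BuLi (2.1 equiv, THF, –78 °C) should give, by deprotonation and iodine–lithium exchange, lithium 2-lithio-3,5-bis(methoxymethoxy)-6-prenylphenoxide F1, and DMF should convert it into 2-hydroxy-4,6-bis(methoxymethoxy)-3-prenylbenzaldehyde F2. Alkyne 19 is deprotonated with n-BuLi to the lithium acetylide F3, which is added to the lithium phenoxide of F2 (preformed with LiN(SiMe3)2) to give the racemic propargylic alcohol F4. MnO2 in CH2Cl2 should oxidise F4 to ynone 21, and Et2NH in EtOH at rt should close ring C through enaminone 22 to flavone 23.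

Step 12. Hydride transfer to the hindered, electron-rich C2 may be slow, or facial discrimination may be poor because ring B with its ortho MOM ether is twisted out of the enone plane. The fallback sets out from 23 and returns at 25. KBH(s-Bu)3 in THF at –78 °C should reduce 23 by 1,4-addition to the racemic flavanone F5. Kinetic resolution by asymmetric transfer hydrogenation with RuCl(p-cymene)[(R,R)-TsDPEN] and HCO2H–Et3N should reduce the (2R)-ketone faster to the cis-(2R,4R)-flavan-4-ol F6, and the unreacted (2S)-flavanone 25 is separated by chromatography.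

Step 13. The enolate may open ring C by β-elimination of the ring A phenoxide, which would erode the configuration at C2, or the oxidant may approach both faces of C3. The fallback sets out from enol silane 24 and returns at 27; no metal enolate is involved. The reduction mixture of step 12 is not hydrolysed but filtered through deactivated alumina to keep 24. Dimethyldioxirane (1.0 equiv, acetone–CH2Cl2, –78 °C) should epoxidise the electron-rich enol ether anti to the C2 aryl group (Rubottom oxidation) in preference to the isolated alkenes and give the silyloxy epoxide F7. AcOH–H2O–THF at 0 °C should open F7 to 27.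

**Further compounds**

F1 | step 11 | lithium 2-lithio-3,5-bis(methoxymethoxy)-6-prenylphenoxide | [Li]Oc1c(CC=C(C)C)c(OCOC)cc(OCOC)c1[Li]
F2 | step 11 | 2-hydroxy-4,6-bis(methoxymethoxy)-3-prenylbenzaldehyde | O=Cc1c(O)c(CC=C(C)C)c(OCOC)cc1OCOC
F3 | step 11 | lithium acetylide of 19 | CC(C)=CCC/C(C)=C/Cc1c(OCOC)c(CC=C(C)C)cc(C#C[Li])c1OCOC
F4 | step 11 | racemic 1-[2-hydroxy-4,6-bis(methoxymethoxy)-3-prenylphenyl]-3-[3-geranyl-2,4-bis(methoxymethoxy)-5-prenylphenyl]prop-2-yn-1-ol | CC(C)=CCC/C(C)=C/Cc1c(OCOC)c(CC=C(C)C)cc(C#CC(O)c2c(O)c(CC=C(C)C)c(OCOC)cc2OCOC)c1OCOC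
F5 | step 12 | racemic 3'-geranyl-5,7,2',4'-tetrakis(methoxymethoxy)-8,5'-diprenylflavanone | CC(C)=CCC/C(C)=C/Cc1c(OCOC)c(CC=C(C)C)cc(C2CC(=O)c3c(OCOC)cc(OCOC)c(CC=C(C)C)c3O2)c1OCOC
F6 | step 12 | (2R,4R)-3'-geranyl-5,7,2',4'-tetrakis(methoxymethoxy)-8,5'-diprenylflavan-4-ol | CC(C)=CCC/C(C)=C/Cc1c(OCOC)c(CC=C(C)C)cc([C@@H]2Oc3c(CC=C(C)C)c(OCOC)cc(OCOC)c3[C@H](O)C2)c1OCOC
F7 | step 13 | 3,4-epoxide of enol silane 24 (epoxide oxygen anti to the C2 aryl group, silyloxy group on C4) | CC(C)=CCC/C(C)=C/Cc1c(OCOC)c(CC=C(C)C)cc([C@H]2Oc3c(CC=C(C)C)c(OCOC)cc(OCOC)c3[C@]3(O[Si](C)(OCC)OCC)O[C@H]23)c1OCOC
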